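## Analysis of the target

The target 26 is an isoflavone: a chromen-4-one (rings A and C) that carries a 2,4-dihydroxyphenyl ring B at C3. Ring A has hydroxyl groups at C5 and C7 and, between them at C6, a 3-hydroxy-3-methylbutyl chain; ring B has a prenyl group at C3', between its hydroxyl groups at C2' and C4'. There is no stereocentre, so the problems are regiochemistry and functional-group tolerance. The sensitive groups are the prenyl alkene and the tertiary alcohol (both ionise in acid and can be trapped by a neighbouring phenol as a chroman), the electron-rich polyphenol rings, and C2 of the pyranone, which adds nucleophiles. The synthesis is hard because C6 and C8 of ring A are electronically alike, so alkylating a finished 5,7-dihydroxyisoflavone would not tell them apart, and because two different five-carbon chains, one hydrated and one not, must be kept distinct. The plan rests on the fact that C4a carries the acyl carbon C4 and is flanked by oxygenated C5 and C8a, with a third oxygen at C7: ring A is an acylphloroglucinol, the fold of a 3,5,7-triketo ester whose ester carbon becomes C5 and whose α-carbon becomes C6. The tertiary oxygen of the C6 chain is separated from C5 by four carbons, exactly where the ring oxygen of a δ-lactone sits, so the ester can be a 6,6-dimethyl-δ-lactone that delivers C5, C6 and the side chain at its final oxidation level.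

## Retrosynthetic reasoning

**26 to 25.** Only O–H bonds are made last. The ring B phenols are carried as methoxymethyl ethers in 25, because these ethers direct the two metalations that build ring B and survive the amide and alkoxide bases used later. The forward step must cleave two aryl acetals without ionising the tertiary alcohol or the prenyl alkene.

**25 to 23.** Ring C is opened at O1–C2 and C2–C3, which removes the single carbon C2 and leaves deoxybenzoin 23. C2 is the only ring C atom that belongs to neither large fragment, and its removal exposes ring A as a free acylphloroglucinol. Forward, a one-carbon unit at the formic acid level condenses at the benzylic methylene to give enaminone 24, and an ortho phenol closes the pyranone. The closure must use the phenol next to the ring hydrogen, not the one next to the alkyl chain.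

**23 to 21.** Ring A is opened at C4a–C5 and C5 is reconnected to the side-chain oxygen, giving triketo lactone 21. No other ring A cut puts the ester carbon at C5. With this cut the ester α-carbon is C6, so the position of the chain is fixed by constitution, and the tertiary alcohol is simply the leaving group. One step then delivers ring A with its three oxygens, the acyl group and the side chain, through trione 22. Forward, C-acylation of the lactone has to win over aldol closure and O-acylation.

**21 to 8 and 19.** The chain is cut between the carbonyl bearing the arylmethyl group and the methylene on its lactone side. This is the one cut that separates ring B from the lactone half and leaves both as stable compounds: Weinreb amide 19 as acyl donor and the terminal carbon of trianion 20 (from diketo lactone 8) as nucleophile. Forward, acylation has to outrun proton transfer from the benzylic methylene of 19.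

**8 to 6 to 3, then 3 to 1.** Two acetyl units are taken off in turn, each as Weinreb amide 4, through dienolate 7 and enolate 5. A single four-carbon acylation of 5 would save a step, but C- versus O-acylation and proton transfer are harder to control there, and the two acetyl transfers are each standard. Lactone 3 comes from anhydride 1 by forming two C–CH3 bonds at one carbonyl, through hydroxy acid 2.

**19 to 17 to 15, then 15 to 13, 13 to 10 and 11, 10 to 9.** The amide comes from acid 17 (through acyl imidazole 18), and the acid from alcohol 15 (through aldehyde 16). The aryl–CH2 bond of 15 is cut to aryllithium 14, obtained from 13 by metalation ortho to an acetal oxygen. The prenyl–aryl bond of 13 is cut to aryllithium 12, metalated between both acetal oxygens of 10, and bromide 11. Resorcinol 9 already has the oxygen pattern of ring B, so both carbon substituents go in by directed metalation with no positional ambiguity.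

## Alternatives that were turned down

**Alternative 1:** Ring C is closed last at C4–C4a by an intramolecular Friedel–Crafts acylation.
- Forward key step: the (Z)-3-aryloxy-2-arylacrylic acid A2 has as its aryloxy part a 5-hydroxy-3,4-dihydrocoumarin (the C6 chain held as a propanoate lactone on O7) and two acetates on ring B. Activation as the mixed anhydride with trifluoroacetic anhydride lets the acyl carbon attack ring A ortho to the ether oxygen, giving isoflavone A1. Two methyl additions to the lactone of A1 and removal of the acetates would finish.
- For: both positions ortho to the ether oxygen give, once the lactone is opened, the same 5,7-dihydroxy-6-alkyl pattern, so ring closure needs no regiocontrol. On this point it is stronger than the chosen route, where step 11 must distinguish two phenols. Ring A also comes nearly ready-made from a phloroglucinol-derived dihydrocoumarin.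
- Against: the acylation runs in strong acid with the prenyl alkene present. More seriously, the tertiary alcohol is made at the very end by adding a methyl organometallic twice to an aryl lactone in a molecule that also holds two aryl acetates, the C4 carbonyl and the electrophilic C2. The acetates would consume reagent, and conjugate addition at C2 opens ring C.
- Comparison: the chosen route gives up the degenerate closure, but it has the side chain at its final oxidation level before ring C exists and uses no carbon nucleophile after step 9.

**Alternative 2:** Ring B is built last by a vinylketene–alkyne benzannulation.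
- Forward key step: enone diazoketone A4, a fully protected ring A/ring C chromone with a 4-diazo-3-oxobut-1-enyl arm at C3, undergoes photochemical Wolff rearrangement to a vinylketene. [2+2] addition of siloxyalkyne A5, four-electron opening of the cyclobutenone and six-electron closure give phenol A3, with the 2'-hydroxyl free, the 4'-oxygen silylated and the prenyl group between them.
- For: the ring B pattern follows from the mechanism without any directing effect, the two ring B oxygens come out differentiated, and the union is convergent. In ring B regiocontrol it is at least as good as the chosen route.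
- Against: it does nothing for ring A. The 6-alkyl-5,7-dioxygenated chromone, with its C6/C8 question and its side chain, must be made first by other means and then carried through formylation, olefination and diazo transfer. The photolysis is run on a chromone, which is itself photoactive, and the ynol silyl ether with a skipped enyne is a delicate partner.
- Comparison: ring B here is a 2-substituted resorcinol that steps 4–6 reach from 9 by directed metalation, so the annulation buys little and costs many steps and three kinds of protecting group.

**Alternative 3:** Ring A is annulated onto a preformed pyranone.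
- Forward key step: 2-methyl-4-pyranone ester A7 already contains ring C, C2 and protected ring B. Its methyl group is deprotonated, the anion opens lactone 3 (C7–C8), and the enolate of the new ketone attacks the neighbouring ester (C5–C6). Aromatisation gives A6, which is the same compound as 25.
- For: O1 and C2 are in place before ring A is made, so ring C raises no regiochemical question, and the sequence ends one step earlier. On both points it is stronger than the chosen route. It uses the same lactone for the side chain.
- Against: A7 is a fully substituted pyranone needing its own synthesis with the sensitive aryl group on board. Strong bases and carbanions add to the unsubstituted ring carbon next to oxygen (the future C2) about as readily as they deprotonate the methyl group. After the lactone is opened, the most acidic site is the methylene between the new ketone and the pyranone, whereas closure needs the enolate on the other side, so the second bond must form through the less stable enolate onto a hindered ester.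
- Comparison: the chosen route forms ring A in one intramolecular acylation whose regiochemistry is written into the chain, from linear intermediates made by three enolate acylations, and accepts the ring C question in exchange.

Key step: step 10

Remarks on the chemistry: Ar stands for 2,4-bis(methoxymethoxy)-3-(3-methylbut-2-en-1-yl)phenyl. Polycarbonyl compounds are drawn as keto tautomers although they exist largely as enols. The single stereocentre of 6, 8 and 21 is racemic and disappears when ring A aromatises.

## Route

Step 1
Reactants: 1 glutaric anhydride
Product: 3 6,6-dimethyltetrahydro-2H-pyran-2-one, via hydroxy acid 2 (not isolated)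
Conditions: MeMgBr (2.5 equiv), THF, −20 → 23 °C; 2 M HCl, 23 °C; distillation
Reagents that add atoms: methylmagnesium bromide, C[Mg]Br
Why: Double Grignard addition: the first equivalent opens the anhydride to a keto carboxylate, the second adds to the ketone while the carboxylate stays inert; the δ-hydroxy acid 2 should lactonise on acidification and distillation.

Step 2
Reactants: 3 6,6-dimethyltetrahydro-2H-pyran-2-one; 4 N-methoxy-N-methylacetamide
Product: 6 rac-3-acetyl-6,6-dimethyltetrahydro-2H-pyran-2-one, via lithium enolate 5 (not isolated)
Conditions: LiN(i-Pr)2, THF, −78 °C; 4, −78 → 0 °C; aq. NH4Cl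
Reagents that add atoms: none
Why: Crossed Claisen-type C-acylation of a lactone lithium enolate by a Weinreb amide; the chelated tetrahedral adduct persists until the quench, so the acidic β-keto lactone does not form while enolate is present and O-acylation is avoided. The new centre is racemic and is erased in step 10.

Step 3
Reactants: 6 rac-3-acetyl-6,6-dimethyltetrahydro-2H-pyran-2-one; 4 N-methoxy-N-methylacetamide
Product: 8 rac-6,6-dimethyl-3-(3-oxobutanoyl)tetrahydro-2H-pyran-2-one, via dilithium dienolate 7 (not isolated)
Conditions: LiN(i-Pr)2 (2.2 equiv), THF, −78 → 0 °C; 4, −78 → 0 °C; aq. NH4Cl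
Reagents that add atoms: none
Why: γ-Acylation of a β-keto ester dianion: the second deprotonation occurs at the acetyl methyl group, and this more basic terminus is the carbon that attacks the Weinreb amide, giving the 3,5-diketo lactone after hydrolysis of the adduct.

Step 4
Reactants: 9 resorcinol
Product: 10 1,3-bis(methoxymethoxy)benzene
Conditions: NaH, MeOCH2Cl, DMF, 0 → 23 °C
Reagents that add atoms: chloromethyl methyl ether, COCCl
Why: O-Alkylation of the bis-phenoxide (Williamson ether synthesis); the acetal ethers direct ortho-lithiation, resist strong base and are removable with mild acid.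

Step 5
Reactants: 10 1,3-bis(methoxymethoxy)benzene; 11 prenyl bromide (1-bromo-3-methylbut-2-ene)
Product: 13 1,3-bis(methoxymethoxy)-2-(3-methylbut-2-en-1-yl)benzene, via aryllithium 12 (not isolated)
Conditions: n-BuLi, THF, 0 → 23 °C; CuI (10 mol %), then 11, −78 → 23 °C
Reagents that add atoms: none
Why: Directed ortho-metalation at the carbon flanked by both acetal oxygens, the most acidic and doubly coordinated site, followed by copper-catalysed allylic substitution at the primary carbon of 11 (SN2 rather than SN2').

Step 6
Reactants: 13 1,3-bis(methoxymethoxy)-2-(3-methylbut-2-en-1-yl)benzene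
Product: 15 2-Ar-ethan-1-ol, via aryllithium 14 (not isolated)
Conditions: n-BuLi, TMEDA, THF, −20 → 0 °C; oxirane, −78 → 23 °C; aq. NH4Cl
Reagents that add atoms: oxirane, C1CO1
Why: A second directed ortho-metalation can only take place ortho to one acetal oxygen, and the two such positions are equivalent by symmetry; ring opening of the epoxide by the aryllithium should give the 2-arylethanol.

Step 7
Reactants: 15 2-Ar-ethan-1-ol
Product: 17 2-Ar-acetic acid, via arylacetaldehyde 16 (not isolated)
Conditions: TEMPO (10 mol %), PhI(OAc)2 (2.2 equiv), MeCN/H2O 1:1, 23 °C
Reagents that add atoms: water, O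
Why: Oxoammonium-catalysed oxidation of a primary alcohol with PhI(OAc)2 as terminal oxidant; in aqueous acetonitrile aldehyde 16 is hydrated and oxidised on to the acid. No chlorine-based oxidant is present and the medium is only weakly acidic, so the prenyl alkene, the electron-rich ring and the acetals should survive.

Step 8
Reactants: 17 2-Ar-acetic acid
Product: 19 2-Ar-N-methoxy-N-methylacetamide, via acyl imidazole 18 (not isolated)
Conditions: 1,1'-carbonyldiimidazole, CH2Cl2, 23 °C; MeNHOMe·HCl, 23 °C
Reagents that add atoms: N,O-dimethylhydroxylamine hydrochloride, CNOC.Cl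
Why: Activation of the acid as its acyl imidazole and aminolysis to the Weinreb amide under essentially neutral conditions.

Step 9
Reactants: 8 rac-6,6-dimethyl-3-(3-oxobutanoyl)tetrahydro-2H-pyran-2-one; 19 2-Ar-N-methoxy-N-methylacetamide
Product: 21 rac-3-(6-Ar-3,5-dioxohexanoyl)-6,6-dimethyltetrahydro-2H-pyran-2-one, via trilithium trienolate 20 (not isolated)
Conditions: 8 (1.5 equiv), LiN(i-Pr)2 (4.5 equiv), THF, −78 → 0 °C; 19, −78 → −20 °C; AcOH, −78 °C; crude product used at once
Reagents that add atoms: none
Why: Terminal acylation of a 1,3,5-tricarbonyl trianion: the last-formed, most basic carbanion at the methyl terminus is the site that attacks the amide. A Weinreb amide is used because its benzylic protons are less acidic than those of the ester, such amides are acylated even by alkyllithiums despite those protons, and the chelated adduct keeps the more acidic product from quenching 20. Excess 20 and a cold acidic quench are used because 21 is prone to self-condensation.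

Step 10
Reactants: 21 rac-3-(6-Ar-3,5-dioxohexanoyl)-6,6-dimethyltetrahydro-2H-pyran-2-one
Product: 23 2-Ar-1-[2,4,6-trihydroxy-3-(3-hydroxy-3-methylbutyl)phenyl]ethan-1-one, via cyclohexanetrione 22 (not isolated)
Conditions: KOt-Bu (2.2 equiv), degassed THF, 0 → 23 °C; AcOH
Reagents that add atoms: none
Why: Two equivalents of a non-nucleophilic alkoxide convert the 1,3,5-triketone section of 21 into its dianion, which turns all three ketones into enolates and leaves the lactone carbonyl as the only electrophile. The carbon between the two distal ketones (the future C4a) attacks that carbonyl (the future C5) in a 6-exo-trig Claisen closure, the tetrahedral intermediate expels the tethered tertiary alkoxide to give trione 22, and proton shifts aromatise 22 to phloroglucinol 23, an irreversible step that pulls the preceding equilibria through. The closest known reaction type is the base-mediated Claisen cyclisation of 3,5,7-triketo esters to acylphloroglucinols; here the alkoxy leaving group is tethered and stays in the product as the side-chain alcohol. No stereocentre is formed, and the racemic lactone centre of 21 becomes the sp2 carbon C6. The selectivity needed is C-acylation over two aldol modes and over O-acylation: the aldol from the lactone α-carbon would create a quaternary carbon that cannot aromatise and can revert, the aldol from the benzylic methylene is shut off because its acceptor ketone is an enolate, and O-acylation to a pyranone is reversible through the liberated alkoxide. The position of the alkyl chain needs no control because that carbon is the lactone α-carbon. Potassium in an aprotic solvent is chosen to avoid tight chelates that hold the chain extended and to avoid solvolysis of the lactone.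

Step 11
Reactants: 23 2-Ar-1-[2,4,6-trihydroxy-3-(3-hydroxy-3-methylbutyl)phenyl]ethan-1-one
Product: 25 3-Ar-5,7-dihydroxy-6-(3-hydroxy-3-methylbutyl)-4H-chromen-4-one, via enaminone 24 (not isolated)
Conditions: Me2NCH(OMe)2 (2 equiv), THF, 60 °C
Reagents that add atoms: N,N-dimethylformamide dimethyl acetal, COC(OC)N(C)C
Why: Condensation of the amide acetal at the doubly activated benzylic methylene gives enaminone 24; 6-endo-trig addition of an ortho phenol and loss of dimethylamine then give the pyranone, the standard deoxybenzoin-to-isoflavone closure. The phenol wedged between the acyl and alkyl groups is buttressed into the stronger hydrogen bond with the ketone, so the phenol next to the ring hydrogen should close the ring and place the chain at C6. The ring B oxygens are blocked, so no benzofuran can form.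

Step 12
Reactants: 25 3-Ar-5,7-dihydroxy-6-(3-hydroxy-3-methylbutyl)-4H-chromen-4-one
Product: 26 3-[2,4-dihydroxy-3-(3-methylbut-2-en-1-yl)phenyl]-5,7-dihydroxy-6-(3-hydroxy-3-methylbutyl)-4H-chromen-4-one
Conditions: HCl (1 M) in MeOH, 23 °C, stopped at full conversion
Reagents that add atoms: none
Why: Acid-catalysed acetal exchange with methanol; aryl methoxymethyl ethers solvolyse through an oxocarbenium ion much faster than a tertiary alcohol or a trisubstituted alkene ionises at this acidity and temperature, so both five-carbon chains should survive a reaction that is not prolonged.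

## Compound list

1 | glutaric anhydride | O=C1CCCC(=O)O1 | starting material
2 | 5-hydroxy-5-methylhexanoic acid | CC(C)(O)CCCC(=O)O | intermediate (not isolated)
3 | 6,6-dimethyltetrahydro-2H-pyran-2-one | CC1(C)CCCC(=O)O1 | intermediate
4 | N-methoxy-N-methylacetamide | CON(C)C(C)=O | starting material
5 | lithium enolate of 3 | [Li]OC1=CCCC(C)(C)O1 | intermediate (not isolated)
6 | rac-3-acetyl-6,6-dimethyltetrahydro-2H-pyran-2-one | CC(=O)C1CCC(C)(C)OC1=O | intermediate
7 | dilithium dienolate of 6 | C=C(O[Li])C1=C(O[Li])OC(C)(C)CC1 | intermediate (not isolated)
8 | rac-6,6-dimethyl-3-(3-oxobutanoyl)tetrahydro-2H-pyran-2-one | CC(=O)CC(=O)C1CCC(C)(C)OC1=O | intermediate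
9 | resorcinol | Oc1cccc(O)c1 | starting material
10 | 1,3-bis(methoxymethoxy)benzene | COCOc1cccc(OCOC)c1 | intermediate
11 | prenyl bromide (1-bromo-3-methylbut-2-ene) | CC(C)=CCBr | starting material
12 | [2,6-bis(methoxymethoxy)phenyl]lithium | [Li]c1c(OCOC)cccc1OCOC | intermediate (not isolated)
13 | 1,3-bis(methoxymethoxy)-2-(3-methylbut-2-en-1-yl)benzene | COCOc1cccc(OCOC)c1CC=C(C)C | intermediate
14 | [2,4-bis(methoxymethoxy)-3-(3-methylbut-2-en-1-yl)phenyl]lithium | [Li]c1ccc(OCOC)c(CC=C(C)C)c1OCOC | intermediate (not isolated)
15 | 2-[2,4-bis(methoxymethoxy)-3-(3-methylbut-2-en-1-yl)phenyl]ethan-1-ol | OCCc1ccc(OCOC)c(CC=C(C)C)c1OCOC | intermediate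
16 | 2-[2,4-bis(methoxymethoxy)-3-(3-methylbut-2-en-1-yl)phenyl]acetaldehyde | O=CCc1ccc(OCOC)c(CC=C(C)C)c1OCOC | intermediate (not isolated)
17 | 2-[2,4-bis(methoxymethoxy)-3-(3-methylbut-2-en-1-yl)phenyl]acetic acid | OC(=O)Cc1ccc(OCOC)c(CC=C(C)C)c1OCOC | intermediate
18 | 1-{[2,4-bis(methoxymethoxy)-3-(3-methylbut-2-en-1-yl)phenyl]acetyl}imidazole | O=C(Cc1ccc(OCOC)c(CC=C(C)C)c1OCOC)n1ccnc1 | intermediate (not isolated)
19 | 2-[2,4-bis(methoxymethoxy)-3-(3-methylbut-2-en-1-yl)phenyl]-N-methoxy-N-methylacetamide | CON(C)C(=O)Cc1ccc(OCOC)c(CC=C(C)C)c1OCOC | intermediate
20 | trilithium trienolate of 8 | C=C(O[Li])C=C(O[Li])C1=C(O[Li])OC(C)(C)CC1 | intermediate (not isolated)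
21 | rac-3-{6-[2,4-bis(methoxymethoxy)-3-(3-methylbut-2-en-1-yl)phenyl]-3,5-dioxohexanoyl}-6,6-dimethyltetrahydro-2H-pyran-2-one | CC1(C)CCC(C(=O)CC(=O)CC(=O)Cc2ccc(OCOC)c(CC=C(C)C)c2OCOC)C(=O)O1 | intermediate
22 | 2-{[2,4-bis(methoxymethoxy)-3-(3-methylbut-2-en-1-yl)phenyl]acetyl}-4-(3-hydroxy-3-methylbutyl)cyclohexane-1,3,5-trione (stereoisomers and tautomers not defined) | O=C(Cc1ccc(OCOC)c(CC=C(C)C)c1OCOC)C1C(=O)CC(=O)C(CCC(C)(C)O)C1=O | intermediate (not isolated)
23 | 2-[2,4-bis(methoxymethoxy)-3-(3-methylbut-2-en-1-yl)phenyl]-1-[2,4,6-trihydroxy-3-(3-hydroxy-3-methylbutyl)phenyl]ethan-1-one | O=C(Cc1ccc(OCOC)c(CC=C(C)C)c1OCOC)c1c(O)cc(O)c(CCC(C)(C)O)c1O | intermediate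
24 | 2-[2,4-bis(methoxymethoxy)-3-(3-methylbut-2-en-1-yl)phenyl]-3-(dimethylamino)-1-[2,4,6-trihydroxy-3-(3-hydroxy-3-methylbutyl)phenyl]prop-2-en-1-one (alkene geometry not defined) | CN(C)C=C(C(=O)c1c(O)cc(O)c(CCC(C)(C)O)c1O)c1ccc(OCOC)c(CC=C(C)C)c1OCOC | intermediate (not isolated)
25 | 3-[2,4-bis(methoxymethoxy)-3-(3-methylbut-2-en-1-yl)phenyl]-5,7-dihydroxy-6-(3-hydroxy-3-methylbutyl)-4H-chromen-4-one | CC(C)=CCc1c(OCOC)ccc(-c2coc3cc(O)c(CCC(C)(C)O)c(O)c3c2=O)c1OCOC | intermediate
26 | 3-[2,4-dihydroxy-3-(3-methylbut-2-en-1-yl)phenyl]-5,7-dihydroxy-6-(3-hydroxy-3-methylbutyl)-4H-chromen-4-one | CC(C)=CCc1c(O)ccc(-c2coc3cc(O)c(CCC(C)(C)O)c(O)c3c2=O)c1O | target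

## Step count and least certain steps

Total step count: 12. Longest linear sequence: 9 steps (steps 4–12, from resorcinol 9); the lactone branch (steps 1–3) joins at step 9.

**Step 10 (key step).** The likeliest failure is attack on the lactone by the enolate oxygen instead of the central carbon, giving translactonisation to a pyranone. A second is loss of reactivity when the lactone α-carbon is also deprotonated. A third is aldol closure from that α-carbon followed by dehydration, which makes the aldol irreversible. The lactone has less support as acyl acceptor than an open-chain alkyl ester. Fallback: the O-acylation path is used on purpose. From 21, DBU in toluene at 60 °C should give by translactonisation 4-hydroxy-3-(3-hydroxy-3-methylbutyl)-6-(3-Ar-2-oxopropyl)-2H-pyran-2-one F1. Mg(OMe)2 in methanol then opens the pyranone to the open-chain methyl 8-Ar-2-(3-hydroxy-3-methylbutyl)-3,5,7-trioxooctanoate F2, the ester class for which magnesium-templated Claisen cyclisation to acylphloroglucinols is established. F2 closes in the same flask with loss of methanol to 23, where the route is rejoined.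

**Step 9.** The benzylic protons of 19 are acidic, so proton transfer to trianion 20 can compete with addition and return both partners unchanged. Product 21 can also begin to cyclise during work-up. Fallback, from 8 and 17 to 21 without a strongly basic carbanion: trianion 20 is trapped with Me3SiCl as the tris(trimethylsilyl) trienol ether F3. Acid 17 is converted under neutral conditions with 1-chloro-N,N,2-trimethylprop-1-en-1-amine into 2-Ar-acetyl chloride F4. The two are combined in CH2Cl2 at −78 → 0 °C, a vinylogous Mukaiyama-type acylation at the terminal carbon as known for 1,3-bis(silyloxy)dienes with acid chlorides. Aqueous work-up hydrolyses the remaining silyl enol ethers and gives 21.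

**Step 11.** Ring closure through the more hindered phenol would put the chain at C8, and the acetal can methylate the most acidic phenol. The predicted preference rests on a hydrogen-bonding argument, not on a constitutional constraint. Fallback: the isomers are separated and the unwanted one is recycled. The angular isomer 3-Ar-5,7-dihydroxy-8-(3-hydroxy-3-methylbutyl)-4H-chromen-4-one F5 is heated with aqueous KOH in methanol; hydroxide adds at C2, ring C opens and formate is lost, returning deoxybenzoin 23 for another pass.

**Step 6.** Metalation can occur at the benzylic and allylic methylene of the prenyl group instead of on the ring, and the chelated aryllithium may open the epoxide slowly. Fallback: the aryllithium is generated by halogen–metal exchange. Commercial 4-bromoresorcinol F6 is converted with NaH and MeOCH2Cl into 1-bromo-2,4-bis(methoxymethoxy)benzene F7. LiN(i-Pr)2 at −78 °C deprotonates F7 between the two acetal oxygens, and CuI-catalysed reaction with 11 gives 1-bromo-2,4-bis(methoxymethoxy)-3-(3-methylbut-2-en-1-yl)benzene F8. n-BuLi at −78 °C exchanges bromine for lithium faster than any deprotonation, giving 14, which is carried on with oxirane to 15.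

**Step 12.** Ionisation of the tertiary alcohol and capture by the phenol at C5 or C7, or protonation of the prenyl alkene and capture by a ring B phenol, would each give a chroman, and methanol could add as well. Fallback: the acid step is moved to a stage where no tertiary alcohol exists, and the end-game is made neutral. From 19, HCl in methanol gives 2-[2,4-dihydroxy-3-(3-methylbut-2-en-1-yl)phenyl]-N-methoxy-N-methylacetamide F9. Allyl bromide and K2CO3 in acetone give the bis(allyl ether) F10. F10 is joined with 20 as in step 9 to the allyl-protected triketo lactone F11, cyclised as in step 10 to the allyl-protected deoxybenzoin F12, and closed as in step 11 to the bis(allyl ether) of the target F13. Pd(PPh3)4 (zerovalent palladium, catalytic) with morpholine in THF at 23 °C then removes both allyl groups and gives 26.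

## Further compounds

F1 | step 10 | 4-hydroxy-3-(3-hydroxy-3-methylbutyl)-6-{3-[2,4-bis(methoxymethoxy)-3-(3-methylbut-2-en-1-yl)phenyl]-2-oxopropyl}-2H-pyran-2-one | CC(C)(O)CCc1c(O)cc(CC(=O)Cc2ccc(OCOC)c(CC=C(C)C)c2OCOC)oc1=O
F2 | step 10 | rac-methyl 8-[2,4-bis(methoxymethoxy)-3-(3-methylbut-2-en-1-yl)phenyl]-2-(3-hydroxy-3-methylbutyl)-3,5,7-trioxooctanoate | COC(=O)C(CCC(C)(C)O)C(=O)CC(=O)CC(=O)Cc1ccc(OCOC)c(CC=C(C)C)c1OCOC
F3 | step 9 | 6,6-dimethyl-2-(trimethylsilyloxy)-3-[1,3-bis(trimethylsilyloxy)buta-1,3-dien-1-yl]-5,6-dihydro-4H-pyran (enol ether geometry not defined) | C=C(O[Si](C)(C)C)C=C(O[Si](C)(C)C)C1=C(O[Si](C)(C)C)OC(C)(C)CC1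
F4 | step 9 | 2-[2,4-bis(methoxymethoxy)-3-(3-methylbut-2-en-1-yl)phenyl]acetyl chloride | ClC(=O)Cc1ccc(OCOC)c(CC=C(C)C)c1OCOC
F5 | step 11 | 3-[2,4-bis(methoxymethoxy)-3-(3-methylbut-2-en-1-yl)phenyl]-5,7-dihydroxy-8-(3-hydroxy-3-methylbutyl)-4H-chromen-4-one | COCOc1ccc(-c2coc3c(CCC(C)(C)O)c(O)cc(O)c3c2=O)c(OCOC)c1CC=C(C)C
F6 | step 6 | 4-bromoresorcinol (4-bromobenzene-1,3-diol) | Oc1ccc(Br)c(O)c1
F7 | step 6 | 1-bromo-2,4-bis(methoxymethoxy)benzene | COCOc1ccc(Br)c(OCOC)c1
F8 | step 6 | 1-bromo-2,4-bis(methoxymethoxy)-3-(3-methylbut-2-en-1-yl)benzene | COCOc1ccc(Br)c(OCOC)c1CC=C(C)C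
F9 | step 12 | 2-[2,4-dihydroxy-3-(3-methylbut-2-en-1-yl)phenyl]-N-methoxy-N-methylacetamide | CON(C)C(=O)Cc1ccc(O)c(CC=C(C)C)c1O
F10 | step 12 | 2-[2,4-bis(allyloxy)-3-(3-methylbut-2-en-1-yl)phenyl]-N-methoxy-N-methylacetamide | CON(C)C(=O)Cc1ccc(OCC=C)c(CC=C(C)C)c1OCC=C
F11 | step 12 | rac-3-{6-[2,4-bis(allyloxy)-3-(3-methylbut-2-en-1-yl)phenyl]-3,5-dioxohexanoyl}-6,6-dimethyltetrahydro-2H-pyran-2-one | CC1(C)CCC(C(=O)CC(=O)CC(=O)Cc2ccc(OCC=C)c(CC=C(C)C)c2OCC=C)C(=O)O1
F12 | step 12 | 2-[2,4-bis(allyloxy)-3-(3-methylbut-2-en-1-yl)phenyl]-1-[2,4,6-trihydroxy-3-(3-hydroxy-3-methylbutyl)phenyl]ethan-1-one | O=C(Cc1ccc(OCC=C)c(CC=C(C)C)c1OCC=C)c1c(O)cc(O)c(CCC(C)(C)O)c1O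
F13 | step 12 | 3-[2,4-bis(allyloxy)-3-(3-methylbut-2-en-1-yl)phenyl]-5,7-dihydroxy-6-(3-hydroxy-3-methylbutyl)-4H-chromen-4-one | CC(C)=CCc1c(OCC=C)ccc(-c2coc3cc(O)c(CCC(C)(C)O)c(O)c3c2=O)c1OCC=C
A1 | alternative 1 | lactone-bridged 5-hydroxyisoflavone diacetate (C6 chain as propanoate lactone on O7) | O=C1CCc2c(O1)cc1occ(-c3ccc(OC(C)=O)c(CC=C(C)C)c3OC(C)=O)c(=O)c1c2O
A2 | alternative 1 | (Z)-2-[2,4-diacetoxy-3-(3-methylbut-2-en-1-yl)phenyl]-3-[(5-hydroxy-2-oxochroman-7-yl)oxy]acrylic acid | O=C1CCc2c(O)cc(O/C=C(/c3ccc(OC(C)=O)c(CC=C(C)C)c3OC(C)=O)C(=O)O)cc2O1
A3 | alternative 2 | 2'-hydroxy-4'-(triisopropylsilyloxy)-3'-prenyl isoflavone with 5,7-bis(methoxymethoxy) and triethylsilyl-protected side chain | CC(C)=CCc1c(O[Si](C(C)C)(C(C)C)C(C)C)ccc(-c2coc3cc(OCOC)c(CCC(C)(C)O[Si](CC)(CC)CC)c(OCOC)c3c2=O)c1O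
A4 | alternative 2 | (E)-3-(4-diazo-3-oxobut-1-en-1-yl)-5,7-bis(methoxymethoxy)-6-[3-methyl-3-(triethylsilyloxy)butyl]-4H-chromen-4-one | [N-]=[N+]=CC(=O)/C=C/c1coc2cc(OCOC)c(CCC(C)(C)O[Si](CC)(CC)CC)c(OCOC)c2c1=O
A5 | alternative 2 | triisopropyl[(5-methylhex-4-en-1-yn-1-yl)oxy]silane | CC(C)=CCC#CO[Si](C(C)C)(C(C)C)C(C)C
A6 | alternative 3 | 2',4'-bis(methoxymethyl) ether of the target (identical with 25) | CC(C)=CCc1c(OCOC)ccc(-c2coc3cc(O)c(CCC(C)(C)O)c(O)c3c2=O)c1OCOC
A7 | alternative 3 | methyl 5-[2,4-bis(methoxymethoxy)-3-(3-methylbut-2-en-1-yl)phenyl]-2-methyl-4-oxo-4H-pyran-3-carboxylate | COC(=O)c1c(C)occ(-c2ccc(OCOC)c(CC=C(C)C)c2OCOC)c1=O
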